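**Plan**

1. Numbering used throughout (bicyclo[3.2.1]octane): C1 bridgehead CH, C2 ketone, C3 C–OMe, C4 =CH, C5 allyl-bearing bridgehead, C6 CHMe, C7 CHAr, C8 bridging ketone; the precursors keep these labels.
2. The retrosynthesis cuts C3=C4 and C1–C2 together (one C-acylation/olefination event), then C5–allyl, C5–C4 (formyl), C6–CH3 and C7–aryl, back to a 4-silyloxycyclopentenone.
3. Enabling feature: the six-membered ring C1–C2–C3–C4–C5–C8 is a 2-methoxycyclohexenone hung on the cyclopentanone C8–C1–C7–C6–C5. C1 is the only enolisable α-carbon of the C8 ketone (C5 is quaternary) and C4 is a formyl carbon on C5, so a two-carbon piece C2–C3 (acyl chloride at C2, phosphonate carbanion at C3) can bridge C1 and C4.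
4. Forward order: the five-membered ring comes first (chiral-pool enone 1, then aryl, methyl, formyl, allyl); the six-membered ring comes last, which completes the bicycle and delivers the methoxy enone at its final oxidation level.
5. Stereochemistry: C7 from the silyloxy centre of 1 (anti conjugate addition, then loss of silanol); C6 by addition anti to the C7 aryl; C5 by allylation anti to the C6 methyl; C1 by the geometric demand of the bridge on an epimerisable centre.

Key step: step 7

Remark: formyl ketone 7 is written as its hydrogen-bonded (Z)-hydroxymethylidene tautomer; 1, 2 (as a THF solution) and 9 are taken as purchased.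

**Route**

Step 1
Reactants: 1 (4S)-4-[(tert-butyldimethylsilyl)oxy]cyclopent-2-en-1-one; 2 3,4-dimethoxyphenylmagnesium bromide
Product: 4 (4S)-4-(3,4-dimethoxyphenyl)cyclopent-2-en-1-one, via silyloxy ketone 3 (not isolated)
Conditions: CuBr·SMe2 (10 mol %), THF, −78 °C; cold 1 M HCl; crude 3, DBU, CH2Cl2, 0 °C
Reagents that add atoms: none
Why: Copper-catalysed 1,4-addition of the aryl Grignard reagent should occur anti to the neighbouring silyloxy group, which fixes the aryl-bearing centre (future C7), and E1cB loss of silanol from the β-silyloxy ketone 3 then gives the enone (conjugate addition/β-elimination).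

Step 2
Reactants: 4 (4S)-4-(3,4-dimethoxyphenyl)cyclopent-2-en-1-one
Product: 5 {[(3R,4S)-4-(3,4-dimethoxyphenyl)-3-methylcyclopent-1-en-1-yl]oxy}trimethylsilane
Conditions: Me2CuLi, Me3SiCl, THF, −78 °C; Et3N, aq. NaHCO3 work-up
Reagents that add atoms: lithium dimethylcuprate, [Li+].C[Cu-]C; chlorotrimethylsilane, C[Si](C)(C)Cl
Why: The Gilman reagent should add to the enone face anti to the adjacent C7 aryl group, setting C6 with methyl trans to aryl, and trapping with Me3SiCl holds the enolate regiochemistry on the C5 side (cuprate conjugate addition with silyl enol ether trapping).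

Step 3
Reactants: 5 {[(3R,4S)-4-(3,4-dimethoxyphenyl)-3-methylcyclopent-1-en-1-yl]oxy}trimethylsilane
Product: 7 (2Z,3R,4S)-4-(3,4-dimethoxyphenyl)-2-(hydroxymethylidene)-3-methylcyclopentan-1-one, via lithium enolate 6 (not isolated)
Conditions: MeLi, THF, 0 °C; then CF3CH2OCHO, −78 °C; 1 M HCl work-up
Reagents that add atoms: methyllithium, [Li]C; 2,2,2-trifluoroethyl formate, O=COCC(F)(F)F
Why: Cleavage of the Si–O bond with MeLi should give the regio-defined lithium enolate 6, whose C5 is formylated by the activated formate ester at low temperature (crossed Claisen formylation); no new stereocentre is formed because C5 becomes trigonal.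

Step 4
Reactants: 7 (2Z,3R,4S)-4-(3,4-dimethoxyphenyl)-2-(hydroxymethylidene)-3-methylcyclopentan-1-one
Product: 8 (1S,4S,5R)-4-(3,4-dimethoxyphenyl)-5-methyl-2-oxo-1-(prop-2-en-1-yl)cyclopentane-1-carbaldehyde
Conditions: allyl methyl carbonate (1.05 equiv), Pd(PPh3)4 (5 mol %), THF, 0 °C to rt
Reagents that add atoms: allyl methyl carbonate, C=CCOC(=O)OC
Why: In this base-free Tsuji–Trost allylation the methoxide released on ionisation of the carbonate deprotonates the acidic formyl ketone, and the soft enolate should attack the π-allyl palladium complex through C5 on the face anti to the adjacent C6 methyl group (O-allylation being reversible under the catalyst), giving the quaternary centre with allyl trans and formyl cis to methyl.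

Step 5
Reactants: 9 methyl 2-(dimethoxyphosphoryl)-2-methoxyacetate
Product: 10 2-(dimethoxyphosphoryl)-2-methoxyacetic acid
Conditions: LiOH·H2O (1.05 equiv), THF/H2O, 0 °C; then 1 M HCl to pH 2
Reagents that add atoms: lithium hydroxide, [Li+].[OH-]
Why: Hydroxide should saponify the carboxylic methyl ester much faster than it attacks the phosphonate methyl esters (ester hydrolysis).

Step 6
Reactants: 10 2-(dimethoxyphosphoryl)-2-methoxyacetic acid
Product: 11 2-(dimethoxyphosphoryl)-2-methoxyacetyl chloride
Conditions: (COCl)2, DMF (cat.), CH2Cl2, 0 °C to rt; concentrated and used crude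
Reagents that add atoms: oxalyl chloride, O=C(Cl)C(=O)Cl
Why: Oxalyl chloride with catalytic DMF should convert the acid into the acid chloride through the Vilsmeier chloroiminium salt without touching the phosphonate (acid chloride formation).

Step 7
Reactants: 8 (1S,4S,5R)-4-(3,4-dimethoxyphenyl)-5-methyl-2-oxo-1-(prop-2-en-1-yl)cyclopentane-1-carbaldehyde; 11 2-(dimethoxyphosphoryl)-2-methoxyacetyl chloride
Product: 13 Kadsurenin D (1S,5S,6R,7R)-7-(3,4-dimethoxyphenyl)-3-methoxy-6-methyl-5-(prop-2-en-1-yl)bicyclo[3.2.1]oct-3-ene-2,8-dione, via keto phosphonate 12 (not isolated)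
Conditions: MgBr2·OEt2, i-Pr2NEt, CH2Cl2, 0 °C, 11 added slowly; then LiCl, MeCN, rt to 40 °C
Reagents that add atoms: none
Why: Proposed new method: magnesium-assisted soft enolisation can only give the C1 enolate of 8 (C5 is quaternary), which should be C-acylated by 11, or by the phosphonoketene that 11 forms with the amine, on the face anti to the C7 aryl group and hence cis to the C5 formyl group to give 12, whose phosphonate carbanion at C3 then adds to the C4 aldehyde and expels dimethyl phosphate to form C3=C4. The closest known reaction types are the magnesium bromide/amine C-acylation of ketones with acid chlorides, the intramolecular Horner–Wadsworth–Emmons closure of keto phosphonates to cyclohexenones under lithium chloride/amine (Masamune–Roush) conditions and the one-flask O-acylation/Horner–Wadsworth–Emmons annulation of hydroxy ketones to butenolides; the C-acylation variant on a 2-formyl ketone is the untested part. The six-membered ring C1–C2–C3–C4–C5–C8 is closed in the olefination, a 6-(enolendo)-exo-trig attack of the C2–C3 enolate on the formyl group, and this closure completes the bicyclo[3.2.1]octane. The only new stereocentre, C1, is controlled by the bridge itself: only the epimer with the acyl chain cis to the formyl group can cyclise, and C1 of 12 is an epimerisable diketone methine, so material should funnel through that epimer. The step needs C- over O-acylation (secured by the magnesium chelate), acylation at C1 ahead of any reaction at the aldehyde (secured by the hindered, non-enolisable neopentyl formyl group, whose aldol adducts revert) and a cis ring alkene (secured by the ring). Both bond formations are irreversible and set free only chloride and phosphate, so the non-enolisable bridged diketone is never exposed to an alkoxide that could open it by retro-Claisen cleavage.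

**Compound list**

1 | (4S)-4-[(tert-butyldimethylsilyl)oxy]cyclopent-2-en-1-one | O=C1C=C[C@@H](O[Si](C)(C)C(C)(C)C)C1 | starting material
2 | 3,4-dimethoxyphenylmagnesium bromide | COc1ccc([Mg]Br)cc1OC | starting material
3 | (3R,4S)-4-[(tert-butyldimethylsilyl)oxy]-3-(3,4-dimethoxyphenyl)cyclopentan-1-one | O=C1C[C@H](c2ccc(OC)c(OC)c2)[C@@H](O[Si](C)(C)C(C)(C)C)C1 | intermediate
4 | (4S)-4-(3,4-dimethoxyphenyl)cyclopent-2-en-1-one | O=C1C[C@H](c2ccc(OC)c(OC)c2)C=C1 | intermediate
5 | {[(3R,4S)-4-(3,4-dimethoxyphenyl)-3-methylcyclopent-1-en-1-yl]oxy}trimethylsilane | C[Si](C)(C)OC1=C[C@H](C)[C@@H](c2ccc(OC)c(OC)c2)C1 | intermediate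
6 | lithium (3R,4S)-4-(3,4-dimethoxyphenyl)-3-methylcyclopent-1-en-1-olate | [Li+].[O-]C1=C[C@H](C)[C@@H](c2ccc(OC)c(OC)c2)C1 | intermediate
7 | (2Z,3R,4S)-4-(3,4-dimethoxyphenyl)-2-(hydroxymethylidene)-3-methylcyclopentan-1-one | O=C1C[C@H](c2ccc(OC)c(OC)c2)[C@@H](C)/C1=C/O | intermediate
8 | (1S,4S,5R)-4-(3,4-dimethoxyphenyl)-5-methyl-2-oxo-1-(prop-2-en-1-yl)cyclopentane-1-carbaldehyde | C=CC[C@]1(C=O)C(=O)C[C@H](c2ccc(OC)c(OC)c2)[C@H]1C | intermediate
9 | methyl 2-(dimethoxyphosphoryl)-2-methoxyacetate | COC(C(=O)OC)P(=O)(OC)OC | starting material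
10 | 2-(dimethoxyphosphoryl)-2-methoxyacetic acid | COC(C(=O)O)P(=O)(OC)OC | intermediate
11 | 2-(dimethoxyphosphoryl)-2-methoxyacetyl chloride | COC(C(=O)Cl)P(=O)(OC)OC | intermediate
12 | (1S,3S,4R,5R)-3-[2-(dimethoxyphosphoryl)-2-methoxyacetyl]-4-(3,4-dimethoxyphenyl)-5-methyl-2-oxo-1-(prop-2-en-1-yl)cyclopentane-1-carbaldehyde (both epimers at the phosphonate carbon) | C=CC[C@]1(C=O)C(=O)[C@@H](C(=O)C(OC)P(=O)(OC)OC)[C@H](c2ccc(OC)c(OC)c2)[C@H]1C | intermediate
13 | Kadsurenin D, (1S,5S,6R,7R)-7-(3,4-dimethoxyphenyl)-3-methoxy-6-methyl-5-(prop-2-en-1-yl)bicyclo[3.2.1]oct-3-ene-2,8-dione | C=CC[C@]12C=C(OC)C(=O)[C@H](C1=O)[C@H](c1ccc(OC)c(OC)c1)[C@H]2C | target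

**Step count and risks**

Total step count: 7. Longest linear sequence: 5 steps (steps 1, 2, 3, 4, 7); steps 5 and 6 prepare the acyl donor.

Steps most likely to fail:

1. Step 7 (Proposed new method). The carbanion of the acyl donor may olefinate the free aldehyde before C1 is acylated, which would give an acyclic alkene of the wrong geometry. The enolate may also be acylated on oxygen, or the amine may cause deformylation. The fallback uses known chemistry, sets out from 8 and comes back at 13. The aldehyde would be masked (HC(OMe)3, pyridinium tosylate, MeOH) as the acetal (2S,3R,4S)-2-(dimethoxymethyl)-4-(3,4-dimethoxyphenyl)-3-methyl-2-(prop-2-en-1-yl)cyclopentan-1-one F1. Its lithium enolate (LiN(SiMe3)2, THF, −78 °C) would be C-acylated at C1 with N-methoxy-N-methyl-2-methoxyacetamide to the diketone (2S,3R,4R,5S)-2-(dimethoxymethyl)-4-(3,4-dimethoxyphenyl)-5-(2-methoxyacetyl)-3-methyl-2-(prop-2-en-1-yl)cyclopentan-1-one F2. Aqueous TsOH would then free the aldehyde (1S,3S,4R,5R)-4-(3,4-dimethoxyphenyl)-3-(2-methoxyacetyl)-5-methyl-2-oxo-1-(prop-2-en-1-yl)cyclopentane-1-carbaldehyde F3 (not isolated). The same acid, or piperidinium acetate, should close the ring by intramolecular aldol condensation between C3 and C4 to give 13.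

2. Step 4. The methoxide released from the carbonate may cleave the formyl group by retro-Claisen attack, and facial control at the new quaternary carbon may be incomplete. The fallback sets out from 7 and comes back at 8. O-Allylation (K2CO3, allyl bromide, acetone) would give the enol ether (2E,3R,4S)-4-(3,4-dimethoxyphenyl)-3-methyl-2-[(prop-2-en-1-yloxy)methylidene]cyclopentan-1-one F4. Heating (toluene, 110 °C) should then deliver the allyl group to C5 by Claisen rearrangement through a chair transition state on the face anti to the C6 methyl group, without palladium or alkoxide, to give 8.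

3. Step 1. During the base-induced elimination, γ-deprotonation at the benzylic position of the 4-aryl enone may cause racemisation and migration of the double bond into conjugation with the arene. The fallback changes the order of events so that the aryl-bearing centre is made last; it sets out from 1 and comes back at 8. Me2CuLi would add to 1 anti to the silyloxy group to give (3S,4S)-4-[(tert-butyldimethylsilyl)oxy]-3-methylcyclopentan-1-one F5 (not isolated). DBU would convert this into (4S)-4-methylcyclopent-2-en-1-one F6. Kinetic α′-deprotonation (LiN(i-Pr)2, THF, −78 °C) and formylation with CF3CH2OCHO would give (4R,5Z)-5-(hydroxymethylidene)-4-methylcyclopent-2-en-1-one F7. Allylation as in step 4 (allyl methyl carbonate, Pd(PPh3)4) would give (1S,5R)-5-methyl-2-oxo-1-(prop-2-en-1-yl)cyclopent-3-ene-1-carbaldehyde F8. Copper-catalysed conjugate addition of 2 (CuBr·SMe2, Me3SiCl, THF, −78 °C; dilute acid work-up) anti to the methyl group should then give 8.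

**Further compounds**

F1 | step 7 | (2S,3R,4S)-2-(dimethoxymethyl)-4-(3,4-dimethoxyphenyl)-3-methyl-2-(prop-2-en-1-yl)cyclopentan-1-one | C=CC[C@]1(C(OC)OC)C(=O)C[C@H](c2ccc(OC)c(OC)c2)[C@H]1C
F2 | step 7 | (2S,3R,4R,5S)-2-(dimethoxymethyl)-4-(3,4-dimethoxyphenyl)-5-(2-methoxyacetyl)-3-methyl-2-(prop-2-en-1-yl)cyclopentan-1-one | C=CC[C@]1(C(OC)OC)C(=O)[C@@H](C(=O)COC)[C@H](c2ccc(OC)c(OC)c2)[C@H]1C
F3 | step 7 | (1S,3S,4R,5R)-4-(3,4-dimethoxyphenyl)-3-(2-methoxyacetyl)-5-methyl-2-oxo-1-(prop-2-en-1-yl)cyclopentane-1-carbaldehyde | C=CC[C@]1(C=O)C(=O)[C@@H](C(=O)COC)[C@H](c2ccc(OC)c(OC)c2)[C@H]1C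
F4 | step 4 | (2E,3R,4S)-4-(3,4-dimethoxyphenyl)-3-methyl-2-[(prop-2-en-1-yloxy)methylidene]cyclopentan-1-one | O=C1C[C@H](c2ccc(OC)c(OC)c2)[C@@H](C)/C1=C\OCC=C
F5 | step 1 | (3S,4S)-4-[(tert-butyldimethylsilyl)oxy]-3-methylcyclopentan-1-one | O=C1C[C@H](C)[C@@H](O[Si](C)(C)C(C)(C)C)C1
F6 | step 1 | (4S)-4-methylcyclopent-2-en-1-one | O=C1C[C@H](C)C=C1
F7 | step 1 | (4R,5Z)-5-(hydroxymethylidene)-4-methylcyclopent-2-en-1-one | O=C1C=C[C@@H](C)/C1=C/O
F8 | step 1 | (1S,5R)-5-methyl-2-oxo-1-(prop-2-en-1-yl)cyclopent-3-ene-1-carbaldehyde | C=CC[C@]1(C=O)C(=O)C=C[C@H]1C
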